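**Plan**
1. Retrosynthetic cuts, in order: the O–Si bonds (one Si(tBu)2 clamp, one TBS ether); the helper bond C3–CO2tBu; O1–C2 (ring C); C2=C3 (Knoevenagel); the C–C bond that brings in the helper ester (Claisen acylation); C6–CH2 (Friedel–Crafts benzylation).
2. Forward: symmetric 2',6'-dihydroxy-4'-methoxyacetophenone is C-benzylated with salicyl alcohol, clamped, carboxylated at its methyl group and condensed with the ring-B aldehyde. Ring C is the only ring of the target that has to be made. It closes last, and the ester and the silicon groups are then removed.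
3. Enabling features: O5 and the phenol oxygen of the 2-hydroxybenzyl ring flank the C6–CH2 bridge (a 2,2'-methylenebisphenol). One silicon atom therefore ties them into an eight-membered ring and leaves the future O1 as the only free phenol, which settles 6- versus 8-benzyl. C3 is alpha to C4=O and can carry a removable ester that makes C2 a doubly activated, two-point-binding acceptor.
4. Stereochemistry: the single centre C2 (R) comes from a cinchona-thiourea catalyst in a stereoconvergent oxa-Michael closure. The E/Z isomers of the alkylidene and the C3 epimers of the adduct all end in one C2 configuration once C3 is stripped.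

Key step: step 5

Remark: flavanone numbering is used throughout (O1, C2, C3, C4, C4a, C5–C8, C8a; ring B primed; the 2-hydroxybenzyl ring doubly primed). For open-chain precursors it denotes the "future" positions.
Assumption: the quinine-derived 9-amino(9-deoxy)-epi thiourea is assumed to deliver oxygen to the C2 face that gives (2R), by analogy with its conjugate additions to chalcone-type acceptors. If the first run gives the (2S) series, the commercial quinidine-derived pseudoenantiomer is used with no other change.

Step 1
Reactants: 1 2',6'-dihydroxy-4'-methoxyacetophenone; 2 salicyl alcohol (2-hydroxybenzyl alcohol)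
Product: 3 1-[2,6-dihydroxy-3-(2-hydroxybenzyl)-4-methoxyphenyl]ethan-1-one
Conditions: BF3·OEt2 (cat.), 1,4-dioxane, rt; 1 in excess (2 equiv), slow addition of 2
Reagents that add atoms: none
Why: Lewis-acid Friedel–Crafts benzylation of an acylphloroglucinol by an ionised o-hydroxybenzyl alcohol is known for C-benzylated dihydrochalcones and flavanones; C3 and C5 of 1 are equivalent by symmetry, so mono-alkylation can give only one regioisomer, and the excess of 1 limits a second alkylation.

Step 2
Reactants: 3 1-[2,6-dihydroxy-3-(2-hydroxybenzyl)-4-methoxyphenyl]ethan-1-one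
Product: 4 1-(6,6-di-tert-butyl-3-hydroxy-1-methoxy-12H-dibenzo[d,g][1,3,2]dioxasilocin-4-yl)ethan-1-one (ring-A O2 and the side-chain phenol O joined through Si(tBu)2, O6–H free)
Conditions: tBu2Si(OTf)2 (1.05 equiv), 2,6-lutidine (2.5 equiv), CH2Cl2–DMF, high dilution, 0 °C to rt
Reagents that add atoms: di-tert-butylsilyl bis(trifluoromethanesulfonate), CC(C)(C)[Si](OS(=O)(=O)C(F)(F)F)(OS(=O)(=O)C(F)(F)F)C(C)(C)C
Why: Cyclic silylene protection of a 2,2'-methylenebisphenol (dibenzodioxasilocine formation) should start at the unhindered side-chain phenol, after which the remaining Si–OTf can reach only the neighbouring ring-A oxygen, whereas the third hydroxyl is chelated to the ketone and sits para to the bridge carbon, out of reach.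

Step 3
Reactants: 4 silylene-clamped acetophenone
Product: 5 tert-butyl 3-(6,6-di-tert-butyl-3-hydroxy-1-methoxy-12H-dibenzo[d,g][1,3,2]dioxasilocin-4-yl)-3-oxopropanoate
Conditions: LiHMDS (3.2 equiv), THF, –78 °C; Boc2O (1.1 equiv), –78 to –20 °C; AcOH quench
Reagents that add atoms: di-tert-butyl dicarbonate, CC(C)(C)OC(=O)OC(=O)OC(C)(C)C
Why: Claisen-type C-acylation of the lithium phenoxide–enolate dianion with Boc2O is standard, the third equivalent of base stores the product as its enolate (which also blocks lactonisation to a 4-hydroxycoumarin), and the hindered silylene is inert to LiHMDS at low temperature.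

Step 4
Reactants: 5 clamped tert-butyl β-keto ester; 6 4-[(tert-butyldimethylsilyl)oxy]benzaldehyde
Product: 7 tert-butyl 2-(clamped aroyl)-3-{4-[(tert-butyldimethylsilyl)oxy]phenyl}prop-2-enoate, used as the E/Z mixture obtained
Conditions: piperidine (20 mol %), AcOH (20 mol %), 4 Å MS, toluene, rt
Reagents that add atoms: none
Why: Knoevenagel condensation under buffered piperidinium acetate catalysis is the standard entry to 2-hydroxyaryl alkylidene β-keto esters, it spares both silyl groups, and the alkene geometry needs no control because step 5 erases it.

Step 5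
Reactants: 7 alkylidene β-keto ester (E/Z mixture)
Product: 10 (2R)-5,2''-O-(di-tert-butylsilylene)-4'-O-TBS-methylphelligrin A, via tert-butyl flavanone-3-carboxylate 8 (not isolated), via flavanone-3-carboxylic acid 9 (not isolated)
Conditions: quinine-derived 9-epi-amino 3,5-bis(trifluoromethyl)phenyl thiourea (10 mol %), toluene, –25 °C; then TsOH·H2O, 80 °C, same flask
Reagents that add atoms: none
Why: The quinuclidine nitrogen acts as general base on the only free phenol (future O1) while the thiourea N–H pair binds the ketone/ester 1,3-dicarbonyl unit, the phenoxide adds to the benzylidene carbon (future C2), protonation of the C3 enolate gives 8, and TsOH then cleaves the tert-butyl ester so that β-keto acid 9 loses CO2. This is the known bifunctional cinchona-thiourea intramolecular oxa-Michael addition of 2-hydroxyaryl alkylidene β-keto esters with one-pot acidic decarboxylation, an established catalytic entry to enantioenriched flavanones. Ring C closes in the 6-endo-trig mode. C2 is controlled by the catalyst alone, which holds nucleophile and acceptor in one chiral pocket and opens one face of C2; the step is stereoconvergent because the alkene geometry of 7 is lost in the planar C3 enolate, the push–pull E/Z isomers should interconvert by reversible amine addition faster than they cyclise (Curtin–Hammett), and the labile C3 centre of 8 is deleted together with the ester. The needed site selectivity, O1 against O5 (6- against 8-benzyl flavanone) and against the side-chain phenol, is secured by the silylene ring, which occupies both competing oxygens. Kinetic control is also needed, and the low temperature, the non-polar solvent and the 2,6-dioxygenated aroyl group, which strongly favours the closed form, should suppress the retro-addition.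

Step 6
Reactants: 10 (2R)-5,2''-O-(di-tert-butylsilylene)-4'-O-TBS-methylphelligrin A
Product: 11 (+)-methylphelligrin A, (2R)-5-hydroxy-2-(4-hydroxyphenyl)-6-(2-hydroxybenzyl)-7-methoxychroman-4-one
Conditions: HF·pyridine, THF, 0 °C to rt (plastic vessel); neutral work-up
Reagents that add atoms: none
Why: Fluoride cleavage of the Si–O bonds under slightly acidic conditions removes clamp and TBS ether together, and the absence of base avoids the phenoxide-triggered opening of ring C (retro-oxa-Michael, p-quinone-methide pathway) that would racemise C2 or scramble the 6- and 8-benzyl isomers.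

**Compound list**
1 | 2',6'-dihydroxy-4'-methoxyacetophenone | CC(=O)c1c(O)cc(OC)cc1O | starting material
2 | salicyl alcohol | OCc1ccccc1O | starting material
3 | 1-[2,6-dihydroxy-3-(2-hydroxybenzyl)-4-methoxyphenyl]ethan-1-one | CC(=O)c1c(O)cc(OC)c(Cc2ccccc2O)c1O | intermediate
4 | silylene-clamped acetophenone | CC(=O)c1c(O)cc(OC)c2c1O[Si](C(C)(C)C)(C(C)(C)C)Oc1ccccc1C2 | intermediate
5 | clamped tert-butyl β-keto ester | CC(C)(C)OC(=O)CC(=O)c1c(O)cc(OC)c2c1O[Si](C(C)(C)C)(C(C)(C)C)Oc1ccccc1C2 | intermediate
6 | 4-[(tert-butyldimethylsilyl)oxy]benzaldehyde | O=Cc1ccc(O[Si](C)(C)C(C)(C)C)cc1 | starting material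
7 | clamped alkylidene β-keto ester, E/Z mixture | CC(C)(C)OC(=O)C(=Cc1ccc(O[Si](C)(C)C(C)(C)C)cc1)C(=O)c1c(O)cc(OC)c2c1O[Si](C(C)(C)C)(C(C)(C)C)Oc1ccccc1C2 | intermediate
8 | tert-butyl (2R)-flavanone-3-carboxylate, clamp and TBS in place, C3 epimers/enol | COc1cc2c(c3c1Cc1ccccc1O[Si](C(C)(C)C)(C(C)(C)C)O3)C(=O)C(C(=O)OC(C)(C)C)[C@H](c1ccc(O[Si](C)(C)C(C)(C)C)cc1)O2 | intermediate (not isolated)
9 | (2R)-flavanone-3-carboxylic acid, clamp and TBS in place, C3 epimers/enol | COc1cc2c(c3c1Cc1ccccc1O[Si](C(C)(C)C)(C(C)(C)C)O3)C(=O)C(C(=O)O)[C@H](c1ccc(O[Si](C)(C)C(C)(C)C)cc1)O2 | intermediate (not isolated)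
10 | (2R)-5,2''-O-(di-tert-butylsilylene)-4'-O-TBS-methylphelligrin A | COc1cc2c(c3c1Cc1ccccc1O[Si](C(C)(C)C)(C(C)(C)C)O3)C(=O)C[C@H](c1ccc(O[Si](C)(C)C(C)(C)C)cc1)O2 | intermediate
11 | (+)-methylphelligrin A, (2R) | COc1cc2c(c(O)c1Cc1ccccc1O)C(=O)C[C@H](c1ccc(O)cc1)O2 | target

Total step count: 6. Longest linear sequence: 6 (1 → 3 → 4 → 5 → 7 → 10 → 11).

**Steps most likely to fail**

Step 5. The enantiomeric purity may erode in three ways. Facial discrimination on the hindered 2,6-dioxygenated aroyl acceptor may be poor, uncatalysed closure may compete, and acid may open and reclose ring C during the hot decarboxylation. The fallback sets C2 by C–C instead of C–O bond formation. It starts from 4. Condensation with N,N-dimethylformamide dimethyl acetal (toluene, 90 °C) would give the clamped enaminone F1. Mild acid (TsOH, CH2Cl2) would close F1, with loss of dimethylamine, to the clamped 2,3-unsubstituted chromone F2. Pd(II)/tBu-PyOx-catalysed asymmetric conjugate addition of commercial 4-(tert-butyldimethylsilyloxy)phenylboronic acid to F2 follows, with the ligand enantiomer chosen for aryl delivery to the face that gives (2R). This returns to the route at 10.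

Step 4. The free phenol may close prematurely onto the new alkylidene under amine promotion, which would give racemic material. Condensation of the electron-rich aldehyde may also be sluggish. The fallback masks the nucleophile until the acceptor is built. It starts from 4. Allyl bromide/K2CO3 in acetone would give the clamped allyl ether F3, and LiHMDS/Boc2O would give the allyl-protected β-keto ester F4. Knoevenagel condensation with 6, now free to be forced, would give the allyl-protected alkylidene F5. Neutral deallylation (Pd(PPh3)4 cat., N-methylaniline, THF, rt) releases the phenol and returns to the route at 7, which is taken at once into step 5.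

Step 2. Silylation may occur at the chelated hydroxyl para to the bridge, and intermolecular bridging may compete with eight-membered ring closure. The fallback blocks the third hydroxyl temporarily. It starts from 3. One equivalent of benzyl bromide with K2CO3 in acetone should alkylate the most acidic and least hindered acylresorcinol hydroxyl to give the mono-benzyl ether F6. With only the two clamp partners left, tBu2Si(OTf)2/2,6-lutidine would give the clamped benzyl ether F7. Hydrogenolysis (H2, Pd/C, EtOAc) then returns to the route at 4.

**Further compounds**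
F1 | step 5 | clamped (E)-3-(dimethylamino)-1-arylprop-2-en-1-one | CN(C)/C=C/C(=O)c1c(O)cc(OC)c2c1O[Si](C(C)(C)C)(C(C)(C)C)Oc1ccccc1C2
F2 | step 5 | clamped 7-methoxychromone (5-O and side-chain O bridged by Si(tBu)2) | O=c1ccoc2cc(OC)c3Cc4ccccc4O[Si](C(C)(C)C)(C(C)(C)C)Oc3c12
F3 | step 4 | clamped acetophenone allyl ether | CC(=O)c1c(OCC=C)cc(OC)c2c1O[Si](C(C)(C)C)(C(C)(C)C)Oc1ccccc1C2
F4 | step 4 | allyl-protected clamped tert-butyl β-keto ester | CC(C)(C)OC(=O)CC(=O)c1c(OCC=C)cc(OC)c2c1O[Si](C(C)(C)C)(C(C)(C)C)Oc1ccccc1C2
F5 | step 4 | allyl-protected clamped alkylidene β-keto ester, E/Z mixture | CC(C)(C)OC(=O)C(=Cc1ccc(O[Si](C)(C)C(C)(C)C)cc1)C(=O)c1c(OCC=C)cc(OC)c2c1O[Si](C(C)(C)C)(C(C)(C)C)Oc1ccccc1C2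
F6 | step 2 | 1-[6-(benzyloxy)-2-hydroxy-3-(2-hydroxybenzyl)-4-methoxyphenyl]ethan-1-one | CC(=O)c1c(OCc2ccccc2)cc(OC)c(Cc2ccccc2O)c1O
F7 | step 2 | clamped acetophenone benzyl ether | CC(=O)c1c(OCc2ccccc2)cc(OC)c2c1O[Si](C(C)(C)C)(C(C)(C)C)Oc1ccccc1C2
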